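## The problem

Compound 21 is a cyclopenta[c]pyridine. The pyridine ring (C1, N2, C3, C4, C4a, C7a) is fused through C4a–C7a to a five-membered ring (C5, C6, C7) in which C7 is a ketone on C7a, and C3 carries a (1E,3E,5S)-3,5-dimethylhepta-1,3-dienyl chain. C5 and C6 are adjacent, fully substituted and oxygenated: C5 bears hydroxyl, methyl ester and C4a; C6 bears methyl, acetoxy and C7. The 5R,6S configuration places ester and acetoxy cis and the two oxygens trans. Neither centre has a hydrogen, so neither can be corrected by epimerisation, and a free C5 alkoxide, being β to the C7 ketone, can open the ring by retro-aldol cleavage of C5–C6, which would flatten C6 as well. Both centres therefore have to be set together, in the bond that joins them, and the C5 oxygen kept masked and away from base until the end. The side-chain stereocentre C5' is too far from the ring to control it or be controlled by it and must come from the chiral pool; its hydrogen is allylic and conjugated through the diene with the pyridine, so strong base and acid threaten it and the E,E-diene. The feature that opens the synthesis is that C5–C6 joins the keto carbon of a pyridin-4-yl glyoxylate (C5 with its ester and C4a) to the α-carbon of lactic acid (C6 with methyl, oxygen and the carboxyl carbon C7), and that C7–C7a then links the lactic carboxyl carbon to the pyridine carbon ortho to the glyoxylate.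

## Retrosynthesis

**21 to 19 (O–Si and O–acetyl bonds).** The C5 oxygen of 21 is traced to the trimethylsilyl ether 20 and the acetate of 20 to the tertiary alcohol 19. With C5–O silylated, the two tertiary hydroxyls need no selective acylation, and no C5 alkoxide can arise before the last step. The forward steps must acylate a hindered tertiary alcohol without strong base and remove silicon without base.

**19 to 16 (C7–C7a).** Cutting the ketone–aryl bond opens the five-membered ring and leads to the aryl bromide 16, in which C7 is the carbonyl of a 1,3-dioxolan-4-one. The neighbouring cut C4a–C5 would need arylation of a fully substituted carbon. C7–C7a is an acylation of an aryl metal, intramolecular and 5-exo, and the acyl donor is the acetal that lactic acid brings with it; its leaving group falls apart to pivalaldehyde and uncovers the C6 hydroxyl. The forward step needs bromine–magnesium exchange to outrun addition of the reagent to the ester and lactone.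

**16 to 14 and 9 (C5–C6, the key cut).** This is the only cut that removes both quaternary stereocentres at once and divides the molecule into two fragments of similar size: the silyl ketene acetal 14 of the lactic acid acetal and the pyridyl keto ester 9.
- C6 follows from self-regeneration of the lactic acid stereocentre: the tert-butyl group of 14 covers one face.
- C5 is the open question, and the mode of the aldol is chosen for it. Seen along the forming bond, C6 offers three gaps: (a) between methyl and C7, beside the exocyclic enolate oxygen; (b) between methyl and the ring oxygen; (c) between the ring oxygen and C7, over the dioxolanone ring and its acetal hydrogen, the tightest.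
- A lithium enolate would hold the keto oxygen in gap (a) through a lithium bridge; the aryl group would then take (b) and the ester (c), which is expected to lead to the C5 epimer.
- Without a bridging metal the keto oxygen should move away from the enolate oxygen into (b); the aryl group then takes (a) and the flat ester (c), which is the arrangement 21 requires. The union is therefore planned as a fluoride-promoted addition of 14, not as a lithium aldol.

**14 to 12, 10 and 11.** The Si–O bond of 14 leads to the cis acetal 12, and its two acetal C–O bonds to (R)-lactic acid 10 and pivalaldehyde 11. The precursor is one crystallisable compound; the forward steps must deliver 12 free of its trans isomer and silylate the enolate 13 on oxygen.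

**9 to 7 (pyridine C4–keto carbon, that is C4a–C5).** The bromine of 7 directs lithiation to the neighbouring C4 and later serves as the handle for ring closure, so no further ring substituent is needed. The forward step asks an amide base to metalate the ring without touching the dienyl chain.

**7 to 5 and 6 (pyridine C2–C1').** A Suzuki cut gives the dienylboronate 5 and 2,5-dibromopyridine 6, whose C2 bromide is the more reactive. It keeps both alkene geometries fixed in 5 and brings the chain in before any sensitive ring functionality exists.

**5 to 1.** The boronate 5 comes from the enyne 4 by hydroboration (sets 1E), 4 from the enal 3 by one-carbon homologation, 3 from (S)-2-methylbutanal 2 by Wittig olefination (sets 3E), and 2 from (S)-2-methylbutan-1-ol 1, which supplies C5'.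

## Roads not taken

Alternative 1: The cut is the C6–O bond, made at the stage of a benzene ring, followed by a change of ring size. A flavin-dependent monooxygenase (O2, NADPH) would hydroxylate the benzaldehyde A1 at the methyl-bearing carbon between its two phenols, and the dearomatised product would close through its side-chain ketone and aldehyde to the azaphilone A2.
- Merits: the oxygenated stereocentre is set catalytically from a flat aromatic precursor, no protecting groups are needed, and the carbon skeleton with the complete side chain is reached in very few steps.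
- Weak points: an enzyme must be found that accepts A1 and delivers the 7S sense. From A2 the ring oxygen must still be exchanged for nitrogen and the six-membered dione contracted to the five-membered hydroxy ester, a rearrangement whose stereochemical course at C5 is unknown and for which no laboratory model close to this substrate is at hand. The acetate would have to survive or follow these steps.
- Comparison: this road is shorter to an advanced intermediate and better in atom economy. The chosen plan sets against it that C5, C6 and the ester are all in place after one bond formation from defined small fragments, with no dependence on enzyme scope or on an uncharted ring contraction.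

Alternative 2: The cuts are C3–C4 and C4a–C7a. Heating the oxazole A3, which carries the dienyl group at its 2-position, the C7 acyl group at its 5-position and a vinyl group on C5 of the future ring, would give by intramolecular Diels–Alder reaction and loss of water the pyridine A4.
- Merits: the pyridine and the five-membered ring form in one thermal step, the tether fixes the regiochemistry, and no organometallic ring closure is needed.
- Weak points: A3 already contains both quaternary stereocentres, so the central problem is moved into a separate acyclic synthesis and not solved. A 5-acyl oxazole is an electron-poor diene and the vinyl group an unactivated dienophile on a quaternary carbon, so high temperature is to be expected, which endangers the side-chain diene and the tertiary acetate.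
- Comparison: in ring construction this road is more economical than the chosen plan, which needs a lithiation and a separate ring closure. The chosen plan sets against it that its key step creates the two stereocentres that Alternative 2 must import.

Alternative 3: The cuts are C4a–C5 and C7–C7a, made in one annulation. The enolate of the citramalate-derived ester A5 would add to the γ-carbon of the 3,4-pyridyne A6, and the aryl anion so formed would attack the dioxolanone carbonyl and expel acetone to give A7.
- Merits: two bonds and the ring form in one operation, and C6 comes from the chiral pool.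
- Weak points: additions to 3,4-pyridynes without a directing substituent are poorly regioselective between the β and γ carbons. C5 is created by a hindered, fully substituted enolate with only the neighbouring C6 to direct it. A precursor of A6 that carries the dienyl chain is itself a multistep target.
- Comparison: in bonds per step this road is better than the chosen plan. The chosen plan sets against it that regiochemistry on the pyridine is fixed beforehand by the positions of bromine and keto ester, and that C6 is set by a rigid acetal and not by open-chain induction. Control at C5 is uncertain in both.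

Key step: step 9

Assumption: 1 and 10 are used as the commercial enantiomers, and 12 is freed from its trans isomer before use, because the trans acetal would give the enantiomeric enolate.

## Route

Step 1
Reactants: 1 (S)-2-methylbutan-1-ol
Product: 2 (S)-2-methylbutanal
Conditions: 2,2,6,6-tetramethylpiperidin-1-oxyl (cat.), NaOCl, KBr, NaHCO3, CH2Cl2/H2O, 0 °C
Reagents that add atoms: none
Why: Anelli oxidation through the oxoammonium salt stops at the aldehyde and is an established way to make this α-branched aldehyde without loss of configuration; the volatile product is used promptly.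

Step 2
Reactants: 2 (S)-2-methylbutanal
Product: 3 (2E,4S)-2,4-dimethylhex-2-enal
Conditions: Ph3P=C(CH3)CHO, toluene, 80 °C
Reagents that add atoms: 2-(triphenylphosphoranylidene)propanal, CC(C=O)=P(c1ccccc1)(c1ccccc1)c1ccccc1
Why: Wittig olefination with a formyl-stabilised ylide gives the trisubstituted (E)-enal directly; the α-stereocentre of 2 is at risk only while the aldehyde is free, so the ylide is used in excess at moderate temperature.

Step 3
Reactants: 3 (2E,4S)-2,4-dimethylhex-2-enal
Product: 4 (3E,5S)-3,5-dimethylhept-3-en-1-yne
Conditions: Me3SiCHN2, LiN(iPr)2, THF, −78 °C to rt; aq NH4Cl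
Reagents that add atoms: (trimethylsilyl)diazomethane, C[Si](C)(C)C=[N+]=[N-]
Why: Colvin rearrangement: the lithiated diazo compound adds 1,2 to the aldehyde, Peterson-type elimination and loss of N2 give an alkylidene carbene, and a 1,2-hydrogen shift gives the terminal alkyne; addition at −78 °C leaves the γ-hydrogen on the stereocentre alone.

Step 4
Reactants: 4 (3E,5S)-3,5-dimethylhept-3-en-1-yne
Product: 5 2-[(1E,3E,5S)-3,5-dimethylhepta-1,3-dien-1-yl]-4,4,5,5-tetramethyl-1,3,2-dioxaborolane
Conditions: pinacolborane, Cp2Zr(H)Cl (cat.), Et3N (cat.), CH2Cl2, 40 °C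
Reagents that add atoms: pinacolborane, CC1(C)OBOC1(C)C
Why: Cp2Zr(H)Cl-catalysed hydroboration of a terminal alkyne is syn and anti-Markovnikov and gives the (E)-alkenylboronate; the trisubstituted alkene is left alone.

Step 5
Reactants: 5 2-[(1E,3E,5S)-3,5-dimethylhepta-1,3-dien-1-yl]-4,4,5,5-tetramethyl-1,3,2-dioxaborolane; 6 2,5-dibromopyridine
Product: 7 5-bromo-2-[(1E,3E,5S)-3,5-dimethylhepta-1,3-dien-1-yl]pyridine
Conditions: Pd(PPh3)4 (cat.), K2CO3, 1,4-dioxane/H2O, 80 °C
Reagents that add atoms: none
Why: Suzuki–Miyaura coupling; zerovalent palladium inserts into the C2–Br bond of 6 (alpha to nitrogen) in preference to C5–Br, and the alkene geometry of 5 is retained.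

Step 6
Reactants: 7 5-bromo-2-[(1E,3E,5S)-3,5-dimethylhepta-1,3-dien-1-yl]pyridine
Product: 9 methyl 2-{5-bromo-2-[(1E,3E,5S)-3,5-dimethylhepta-1,3-dien-1-yl]pyridin-4-yl}-2-oxoacetate, via aryllithium 8 (not isolated)
Conditions: LiN(iPr)2, THF, −78 °C; then added to (CO2Me)2 (excess), THF, −78 °C; aq NH4Cl
Reagents that add atoms: dimethyl oxalate, COC(=O)C(=O)OC
Why: Directed ortho-lithiation: LiN(iPr)2 removes H4, the ring proton ortho to bromine, as in 3-bromopyridines; addition of 8 to excess dimethyl oxalate at −78 °C stops at the α-keto ester because the tetrahedral adduct persists until work-up.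

Step 7
Reactants: 10 (R)-lactic acid; 11 pivalaldehyde
Product: 12 (2R,5R)-2-tert-butyl-5-methyl-1,3-dioxolan-4-one
Conditions: TsOH·H2O (cat.), H2SO4 (cat.), pentane, reflux with water separator; crystallisation from pentane/Et2O, −78 °C
Reagents that add atoms: none
Why: Acid-catalysed acetalisation with azeotropic removal of water; the cis acetal is the main isomer and is purified by low-temperature crystallisation, and the lactic acid stereocentre is not touched.

Step 8
Reactants: 12 (2R,5R)-2-tert-butyl-5-methyl-1,3-dioxolan-4-one
Product: 14 (2R)-2-tert-butyl-5-methyl-4-(trimethylsilyloxy)-1,3-dioxole, via lithium enolate 13 (not isolated)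
Conditions: LiN(iPr)2, THF, −78 °C; Me3SiCl, −78 to 0 °C; pentane, filtration
Reagents that add atoms: chlorotrimethylsilane, C[Si](C)(C)Cl
Why: Deprotonation gives the planar enolate 13, whose only stereocentre is the acetal carbon; O-silylation, the usual course for fully substituted ester enolates, gives 14, and the salt-free work-up removes LiCl, which would bind fluoride in step 9.

Step 9
Reactants: 14 (2R)-2-tert-butyl-5-methyl-4-(trimethylsilyloxy)-1,3-dioxole; 9 methyl 2-{5-bromo-2-[(1E,3E,5S)-3,5-dimethylhepta-1,3-dien-1-yl]pyridin-4-yl}-2-oxoacetate
Product: 16 methyl (2R)-2-{5-bromo-2-[(1E,3E,5S)-3,5-dimethylhepta-1,3-dien-1-yl]pyridin-4-yl}-2-[(2R,4S)-2-tert-butyl-4-methyl-5-oxo-1,3-dioxolan-4-yl]-2-(trimethylsilyloxy)acetate, via tetrabutylammonium enolate 15 (not isolated)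
Conditions: Bu4N[Ph3SiF2] (0.1 equiv), THF, −78 to −40 °C
Reagents that add atoms: none
Why: Fluoride from Bu4N[Ph3SiF2] takes the silyl group from 14 to give the metal-free enolate 15 and Me3SiF; 15 adds to the keto carbonyl of 9, which cannot enolise and is far more electrophilic than its ester, and the hindered alkoxide is silylated by Me3SiF or by 14, which carries the chain and closes the retro-aldol path. The closest known reaction types are the fluoride-promoted aldol addition of silyl enol ethers and ketene acetals through an extended transition state and the aldol additions of lactic acid dioxolanone enolates to ketones with self-regeneration of the stereocentre. No ring is closed; only the C5–C6 bond forms. C6 is controlled by the acetal carbon of 14: the tert-butyl group covers one face of the planar enolate, the bond forms on the other face where the hydrogen of 12 stood, and the methyl group stays cis to tert-butyl, so 12 is substituted with retention. C5 is controlled by the relative orientation of the partners: seen along the new bond, the gap over the dioxolanone ring (between ring oxygen and C7, above the acetal hydrogen) is the tightest, the gap between methyl and ring oxygen is open, and the gap between methyl and C7 lies beside the enolate oxygen. With no metal to bridge them the keto oxygen should keep away from the enolate oxygen and sit anti to C7, the ortho-bromopyridyl group should then take the gap beside the enolate oxygen and leave the flat ester over the ring, which after ring closure puts the ester cis to the C6 oxygen and the C5 oxygen cis to methyl, as in 21. A lithium enolate is avoided for this reason: its closed transition state would hold the keto oxygen beside the enolate oxygen, send the aryl group to the open gap and the ester over the ring, and so is expected to favour the C5 epimer. The step needs attack at the keto group only and both facial selectivities; the first is secured by the electrophilicity of the 1,2-dicarbonyl, the second by tert-butyl, and the third, the least certain, by the bridge-free transition state and the size difference between aryl and ester.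

Step 10
Reactants: 16 methyl (2R)-2-{5-bromo-2-[(1E,3E,5S)-3,5-dimethylhepta-1,3-dien-1-yl]pyridin-4-yl}-2-[(2R,4S)-2-tert-butyl-4-methyl-5-oxo-1,3-dioxolan-4-yl]-2-(trimethylsilyloxy)acetate
Product: 19 methyl (5R,6S)-3-[(1E,3E,5S)-3,5-dimethylhepta-1,3-dien-1-yl]-6-hydroxy-6-methyl-7-oxo-5-(trimethylsilyloxy)-6,7-dihydro-5H-cyclopenta[c]pyridine-5-carboxylate, via arylmagnesium chloride 17 (not isolated), via tricyclic chloromagnesium hemiketal alkoxide 18 (not isolated)
Conditions: iPrMgCl·LiCl (1.1 equiv), THF, −20 to 0 °C; aq NH4Cl
Reagents that add atoms: none
Why: Bromine–magnesium exchange followed by Parham-type cyclisation: 17 adds 5-exo-trig to the dioxolanone carbonyl, the only carbonyl it can reach without forming a four-membered ring; 18 collapses on work-up to the C7 ketone with loss of pivalaldehyde, which frees the C6 hydroxyl, and no stereocentre is touched.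

Step 11
Reactants: 19 methyl (5R,6S)-3-[(1E,3E,5S)-3,5-dimethylhepta-1,3-dien-1-yl]-6-hydroxy-6-methyl-7-oxo-5-(trimethylsilyloxy)-6,7-dihydro-5H-cyclopenta[c]pyridine-5-carboxylate
Product: 20 methyl (5R,6S)-6-acetoxy-3-[(1E,3E,5S)-3,5-dimethylhepta-1,3-dien-1-yl]-6-methyl-7-oxo-5-(trimethylsilyloxy)-6,7-dihydro-5H-cyclopenta[c]pyridine-5-carboxylate
Conditions: Ac2O, 4-(dimethylamino)pyridine, Et3N, CH2Cl2, rt to 40 °C
Reagents that add atoms: acetic anhydride, CC(=O)OC(C)=O
Why: Steglich-type acetylation of a tertiary alcohol by nucleophilic catalysis; C6–OH is the only free hydroxyl, and the weakly basic medium avoids a C6 alkoxide that could cleave C5–C6.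

Step 12
Reactants: 20 methyl (5R,6S)-6-acetoxy-3-[(1E,3E,5S)-3,5-dimethylhepta-1,3-dien-1-yl]-6-methyl-7-oxo-5-(trimethylsilyloxy)-6,7-dihydro-5H-cyclopenta[c]pyridine-5-carboxylate
Product: 21 methyl (5R,6S)-6-acetoxy-3-[(1E,3E,5S)-3,5-dimethylhepta-1,3-dien-1-yl]-5-hydroxy-6-methyl-7-oxo-6,7-dihydro-5H-cyclopenta[c]pyridine-5-carboxylate
Conditions: HF·pyridine, pyridine, THF, 0 °C
Reagents that add atoms: none
Why: Cleavage of the trimethylsilyl ether by HF·pyridine under buffered, non-basic conditions; without base there is no retro-aldol opening, and the trans arrangement of the C5 and C6 oxygens on the five-membered ring disfavours acetyl migration.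

## Compound list

1 | (S)-2-methylbutan-1-ol | CC[C@H](C)CO | starting material
2 | (S)-2-methylbutanal | CC[C@H](C)C=O | intermediate
3 | (2E,4S)-2,4-dimethylhex-2-enal | CC[C@H](C)/C=C(C)/C=O | intermediate
4 | (3E,5S)-3,5-dimethylhept-3-en-1-yne | CC[C@H](C)/C=C(C)/C#C | intermediate
5 | 2-[(1E,3E,5S)-3,5-dimethylhepta-1,3-dien-1-yl]-4,4,5,5-tetramethyl-1,3,2-dioxaborolane | CC[C@H](C)/C=C(C)/C=C/B1OC(C)(C)C(C)(C)O1 | intermediate
6 | 2,5-dibromopyridine | Brc1ccc(Br)nc1 | starting material
7 | 5-bromo-2-[(1E,3E,5S)-3,5-dimethylhepta-1,3-dien-1-yl]pyridine | CC[C@H](C)/C=C(C)/C=C/c1ccc(Br)cn1 | intermediate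
8 | {5-bromo-2-[(1E,3E,5S)-3,5-dimethylhepta-1,3-dien-1-yl]pyridin-4-yl}lithium | CC[C@H](C)/C=C(C)/C=C/c1cc([Li])c(Br)cn1 | intermediate (not isolated)
9 | methyl 2-{5-bromo-2-[(1E,3E,5S)-3,5-dimethylhepta-1,3-dien-1-yl]pyridin-4-yl}-2-oxoacetate (fragment 2) | CC[C@H](C)/C=C(C)/C=C/c1cc(C(=O)C(=O)OC)c(Br)cn1 | intermediate
10 | (R)-lactic acid | C[C@@H](O)C(=O)O | starting material
11 | pivalaldehyde (2,2-dimethylpropanal) | CC(C)(C)C=O | starting material
12 | (2R,5R)-2-tert-butyl-5-methyl-1,3-dioxolan-4-one (cis acetal, fragment 1) | C[C@H]1O[C@@H](C(C)(C)C)OC1=O | intermediate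
13 | lithium (2R)-2-tert-butyl-5-methyl-1,3-dioxol-4-olate | [Li]OC1=C(C)O[C@@H](C(C)(C)C)O1 | intermediate (not isolated)
14 | (2R)-2-tert-butyl-5-methyl-4-(trimethylsilyloxy)-1,3-dioxole | C[Si](C)(C)OC1=C(C)O[C@@H](C(C)(C)C)O1 | intermediate
15 | tetrabutylammonium (2R)-2-tert-butyl-5-methyl-1,3-dioxol-4-olate | [O-]C1=C(C)O[C@@H](C(C)(C)C)O1.CCCC[N+](CCCC)(CCCC)CCCC | intermediate (not isolated)
16 | methyl (2R)-2-{5-bromo-2-[(1E,3E,5S)-3,5-dimethylhepta-1,3-dien-1-yl]pyridin-4-yl}-2-[(2R,4S)-2-tert-butyl-4-methyl-5-oxo-1,3-dioxolan-4-yl]-2-(trimethylsilyloxy)acetate | CC[C@H](C)/C=C(C)/C=C/c1cc(c(Br)cn1)[C@](O[Si](C)(C)C)(C(=O)OC)[C@]1(C)O[C@@H](C(C)(C)C)OC1=O | intermediate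
17 | arylmagnesium chloride from 16 (MgCl in place of Br at pyridine C5) | CC[C@H](C)/C=C(C)/C=C/c1cc(c([Mg]Cl)cn1)[C@](O[Si](C)(C)C)(C(=O)OC)[C@]1(C)O[C@@H](C(C)(C)C)OC1=O | intermediate (not isolated)
18 | chloromagnesium alkoxide of the tricyclic hemiketal formed by addition of the aryl carbon of 17 to its dioxolanone carbonyl (dioxolane cis-fused on C6–C7) | CC[C@H](C)/C=C(C)/C=C/c1cc2c(cn1)[C@@]3(O[Mg]Cl)O[C@H](C(C)(C)C)O[C@@]3(C)[C@@]2(O[Si](C)(C)C)C(=O)OC | intermediate (not isolated)
19 | methyl (5R,6S)-3-[(1E,3E,5S)-3,5-dimethylhepta-1,3-dien-1-yl]-6-hydroxy-6-methyl-7-oxo-5-(trimethylsilyloxy)-6,7-dihydro-5H-cyclopenta[c]pyridine-5-carboxylate | CC[C@H](C)/C=C(C)/C=C/c1cc2c(cn1)C(=O)[C@@](C)(O)[C@@]2(O[Si](C)(C)C)C(=O)OC | intermediate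
20 | methyl (5R,6S)-6-acetoxy-3-[(1E,3E,5S)-3,5-dimethylhepta-1,3-dien-1-yl]-6-methyl-7-oxo-5-(trimethylsilyloxy)-6,7-dihydro-5H-cyclopenta[c]pyridine-5-carboxylate | CC[C@H](C)/C=C(C)/C=C/c1cc2c(cn1)C(=O)[C@@](C)(OC(C)=O)[C@@]2(O[Si](C)(C)C)C(=O)OC | intermediate
21 | methyl (5R,6S)-6-acetoxy-3-[(1E,3E,5S)-3,5-dimethylhepta-1,3-dien-1-yl]-5-hydroxy-6-methyl-7-oxo-6,7-dihydro-5H-cyclopenta[c]pyridine-5-carboxylate | CC[C@H](C)/C=C(C)/C=C/c1cc2c(cn1)C(=O)[C@@](C)(OC(C)=O)[C@@]2(O)C(=O)OC | target

## Step count and least certain steps

Total step count: 12. Longest linear sequence: 10 steps (steps 1 to 6 and 9 to 12, from 1 to 21).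

**Step 9 (key step).**
- What may go wrong: poor or inverted facial selectivity at the keto carbon. The addition of the metal-free enolate is reversible until the hindered alkoxide is silylated, so the product ratio may reflect the rates of silyl transfer and not the extended transition state, and the size difference between aryl and ester may not be large enough. A slow silyl transfer would also give the enolate time to fragment.
- Mitigation within the step: the two C5 epimers are diastereomers and should be separable, and the unwanted one can in principle be returned through desilylation and retro-aldol, since the enolate keeps its acetal stereocentre.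
- Fallback, setting out from 12 and 7 and returning at 16: the order of bond formation at C5 is reversed, so that C5 is set by 1,2-induction from C6 and not by the relative orientation of two fragments. The lithium enolate 13 is C-acylated with dimethyl oxalate at −78 °C, again trans to tert-butyl, to give methyl 2-[(2R,4S)-2-tert-butyl-4-methyl-5-oxo-1,3-dioxolan-4-yl]-2-oxoacetate F1. The aryllithium 8 is added to F1 in the presence of MgBr2·OEt2, where a chelate between the keto oxygen and the acetal oxygen on C6 should steer the aryl group past the methyl group, to give methyl (2R)-2-{5-bromo-2-[(1E,3E,5S)-3,5-dimethylhepta-1,3-dien-1-yl]pyridin-4-yl}-2-[(2R,4S)-2-tert-butyl-4-methyl-5-oxo-1,3-dioxolan-4-yl]-2-hydroxyacetate F2. N-(trimethylsilyl)imidazole then silylates F2 to 16.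

**Step 6.**
- What may go wrong: the amide base may attack the dienyl chain instead of the ring, by conjugate addition or by removal of the C5' hydrogen, which is conjugated with the pyridine through the diene; that would erode the side-chain configuration. The lithiated bromopyridine may also lose LiBr or let bromine migrate if it warms.
- Fallback, setting out from 6 and 5 and returning at 9: the keto ester is installed before the chain. 6 is lithiated at C4 with LiN(iPr)2 at −78 °C and quenched with dimethyl oxalate to give methyl 2-(2,5-dibromopyridin-4-yl)-2-oxoacetate F3. Suzuki coupling of F3 with 5 under water-free conditions (Pd(PPh3)4, CsF, 1,4-dioxane) at the C2 bromide, which is alpha to nitrogen and unhindered, then gives 9.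

**Step 10.**
- What may go wrong: bromine–magnesium exchange on the hindered bromide may be slower than addition of the reagent to the lactone or ester, the arylmagnesium may be protonated instead of cyclising, and the magnesium alkoxide at C6 may trigger silyl migration or cleavage of C5–C6.
- Fallback, setting out from 16 and returning at 19: the acyl acceptor is turned into an aldehyde equivalent and closed under neutral conditions. iBu2AlH at −78 °C reduces the dioxolanone carbonyl to the lactol methyl (2R)-2-{5-bromo-2-[(1E,3E,5S)-3,5-dimethylhepta-1,3-dien-1-yl]pyridin-4-yl}-2-[(2R,4S)-2-tert-butyl-5-hydroxy-4-methyl-1,3-dioxolan-4-yl]-2-(trimethylsilyloxy)acetate F4. Intramolecular Nozaki–Hiyama–Kishi addition (CrCl2, NiCl2 cat., DMF) closes C7–C7a and, after loss of pivalaldehyde, gives the diol methyl (5R,6R)-3-[(1E,3E,5S)-3,5-dimethylhepta-1,3-dien-1-yl]-6,7-dihydroxy-6-methyl-5-(trimethylsilyloxy)-6,7-dihydro-5H-cyclopenta[c]pyridine-5-carboxylate F5 (either configuration at C7). MnO2 oxidises its secondary pyridylic alcohol to 19.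

**Step 11.**
- What may go wrong: slow acylation of a tertiary hydroxyl flanked by two fully substituted carbons; forcing conditions invite silyl migration or base-induced ring opening.
- Fallback, setting out from 19 and returning at 20 (no new compound, F0): the alcohol is acylated as its alkoxide instead of by nucleophilic catalysis, by deprotonation with LiN(SiMe3)2 at −78 °C and immediate quench with acetyl chloride, so that the alkoxide lives only at low temperature.

## Further compounds

F1 | step 9 | methyl 2-[(2R,4S)-2-tert-butyl-4-methyl-5-oxo-1,3-dioxolan-4-yl]-2-oxoacetate | COC(=O)C(=O)[C@]1(C)O[C@@H](C(C)(C)C)OC1=O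
F2 | step 9 | methyl (2R)-2-{5-bromo-2-[(1E,3E,5S)-3,5-dimethylhepta-1,3-dien-1-yl]pyridin-4-yl}-2-[(2R,4S)-2-tert-butyl-4-methyl-5-oxo-1,3-dioxolan-4-yl]-2-hydroxyacetate | CC[C@H](C)/C=C(C)/C=C/c1cc(c(Br)cn1)[C@](O)(C(=O)OC)[C@]1(C)O[C@@H](C(C)(C)C)OC1=O
F3 | step 6 | methyl 2-(2,5-dibromopyridin-4-yl)-2-oxoacetate | COC(=O)C(=O)c1cc(Br)ncc1Br
F4 | step 10 | methyl (2R)-2-{5-bromo-2-[(1E,3E,5S)-3,5-dimethylhepta-1,3-dien-1-yl]pyridin-4-yl}-2-[(2R,4S)-2-tert-butyl-5-hydroxy-4-methyl-1,3-dioxolan-4-yl]-2-(trimethylsilyloxy)acetate (lactol, both anomers) | CC[C@H](C)/C=C(C)/C=C/c1cc(c(Br)cn1)[C@](O[Si](C)(C)C)(C(=O)OC)[C@]1(C)O[C@@H](C(C)(C)C)OC1O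
F5 | step 10 | methyl (5R,6R)-3-[(1E,3E,5S)-3,5-dimethylhepta-1,3-dien-1-yl]-6,7-dihydroxy-6-methyl-5-(trimethylsilyloxy)-6,7-dihydro-5H-cyclopenta[c]pyridine-5-carboxylate (either configuration at C7) | CC[C@H](C)/C=C(C)/C=C/c1cc2c(cn1)C(O)[C@@](C)(O)[C@@]2(O[Si](C)(C)C)C(=O)OC
F0 | step 11 | none | none
A1 | alternative 1 | 2,4-dihydroxy-3-methyl-6-[(3E,5E,7S)-5,7-dimethyl-2-oxonona-3,5-dien-1-yl]benzaldehyde | CC[C@H](C)/C=C(C)/C=C/C(=O)Cc1cc(O)c(C)c(O)c1C=O
A2 | alternative 1 | (7S)-3-[(1E,3E,5S)-3,5-dimethylhepta-1,3-dien-1-yl]-7-hydroxy-7-methyl-6H-isochromene-6,8(7H)-dione | CC[C@H](C)/C=C(C)/C=C/C1=CC2=CC(=O)[C@](C)(O)C(=O)C2=CO1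
A3 | alternative 2 | methyl (2R,3S)-3-acetoxy-4-{2-[(1E,3E,5S)-3,5-dimethylhepta-1,3-dien-1-yl]-1,3-oxazol-5-yl}-2-ethenyl-3-methyl-4-oxo-2-(triethylsilyloxy)butanoate | CC[C@H](C)/C=C(C)/C=C/c1ncc(o1)C(=O)[C@@](C)(OC(C)=O)[C@](O[Si](CC)(CC)CC)(C=C)C(=O)OC
A4 | alternative 2 | methyl (5R,6S)-6-acetoxy-3-[(1E,3E,5S)-3,5-dimethylhepta-1,3-dien-1-yl]-6-methyl-7-oxo-5-(triethylsilyloxy)-6,7-dihydro-5H-cyclopenta[c]pyridine-5-carboxylate | CC[C@H](C)/C=C(C)/C=C/c1cc2c(cn1)C(=O)[C@@](C)(OC(C)=O)[C@@]2(O[Si](CC)(CC)CC)C(=O)OC
A5 | alternative 3 | methyl 2-(triethylsilyloxy)-2-[(4S)-2,2,4-trimethyl-5-oxo-1,3-dioxolan-4-yl]acetate (either configuration at C2) | COC(=O)C(O[Si](CC)(CC)CC)[C@]1(C)OC(C)(C)OC1=O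
A6 | alternative 3 | 6-[(1E,3E,5S)-3,5-dimethylhepta-1,3-dien-1-yl]-3,4-didehydropyridine | CC[C@H](C)/C=C(C)/C=C/C1=CC#CC=N1
A7 | alternative 3 | methyl (5R,6S)-3-[(1E,3E,5S)-3,5-dimethylhepta-1,3-dien-1-yl]-6-hydroxy-6-methyl-7-oxo-5-(triethylsilyloxy)-6,7-dihydro-5H-cyclopenta[c]pyridine-5-carboxylate | CC[C@H](C)/C=C(C)/C=C/c1cc2c(cn1)C(=O)[C@@](C)(O)[C@@]2(O[Si](CC)(CC)CC)C(=O)OC
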